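We decide to keep a ledger of L and to charge each L that goes to E two X: one taken in L + X, and one bound as G by the D it leaves. That second charge is our guess, since the earlier runs do not show it.

- larch: L 0.050 M; X 0.30 M; Q 2 mM; run made earlier
- flask: L 0.10 M; X 0.300 M; Q 2.00 mM; time 10 min

- larch (time / s: L / %, E / %): 10.0: 90.8, 8.8; 20.0: 84.5, 16.2; 30.0: 76.1, 20.8; 40.0: 71.6, 25.6; 50.0: 66.3, 30.2; 60.0: 60.6, 35.9

(standard deviation of a reading: 1 percentage point)

- amounts and yields of D count J too
- what was read earlier has a scatter of 1 percentage point, one standard deviation
- steps that have been proposed: L + X -> D + E; X + D <-> G; X + D <-> J; L + Q -> Z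
- the earlier runs do not show how much of X is bound; that part of a forecast is a guess

1. part of the L that has reacted at 10 min
2. share of free X in free X and G together, at 10 min

First entry, Z. At the last larch reading, 3.50% of the L stands neither as L nor as E, close to the 4.00% that the larch charge of Q could take, so in the flask we book 2.00% as Z.

Second entry, E, is paid from free X, and the rate of L + X goes with free X times L. We name the reach, the X charge over twice the L charge, 150%: the most E, as a fraction of the L charge, that X can pay for at two X each. Free X, as a fraction of its charge, is then one minus E over the reach. In this flask the reach is more than the L left to pay for, so between L and X, L is the limiting reagent, and on our ledger 34.7% of the X stays over when that L is used up.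

The last larch reading, with X at its mean, gives a rate constant, as a reading, of 0.0275 M⁻¹ s⁻¹. Free X over L left then grows exponentially, with exponent 1.72 at the asked time. The books close with L left at 6.92% and E at 91.1%. We commit to 93.1% reacted, free X at 39.3% of its charge, and a free share of 56.4%.

The forecast gave 94% reacted and a free share of 75%, the second “which is a guess”, and our share differs from it. The flask gives 93.3% and 56.6%.

    L + X → D + E (k = 0.0280 M⁻¹ s⁻¹)
    X + D ⇌ G, settled at all times (K = 5100 M⁻¹)
    X + D ⇌ J, settled at all times (K = 60.0 M⁻¹)
    L + Q → Z (k = 0.720 M⁻¹ s⁻¹)

By 1.00 min the flask held 3.30% of its Q, Z stood at 1.93%, and L + X had 38% of its turnover up to the asked time behind it. L + X then ran on to E at 91.3% by 10.0 min, with G at 90.1% of the L charge.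

In the same flask with 0.075 M of X the reach is 37.5%, so on our ledger E should stand just under that. The computed flask shows, at 10.0 min, E at 34.5%, 9.18% of its X free, and 36.5% of the L reacted.

All runs are calculated with constants of no real substance; noise was put on by code.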